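The pitfall with this set of flasks was to treat the target as a product that piles up, so that more time and more turnover mean more of it.

in all of them: time 6.0 h
- epsilon: starting material 0.20 M (fed, over 5.0 h); reagent 0.260 M; temperature 5 °C; all else is in the flask from the start; the feed brings no volume worth counting
- delta: starting material 0.20 M; reagent 0.260 M; temperature 5 °C; everything together at the start
- gamma: starting material 0.20 M; reagent 0.260 M; everything together at the start at −15 °C, warmed to 5 °C at 5.0 h
- beta: starting material 0.20 M (in portions, 4, over 5.0 h); reagent 0.260 M; temperature 5 °C; first portion at the start, last at 5.0 h
- zeta: starting material 0.20 M; reagent 0.260 M (fed, over 5.0 h); temperature 5 °C; all else is in the flask from the start; the feed brings no volume worth counting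
- eta: starting material 0.20 M (fed, over 5.0 h); reagent 0.260 M; the addition at −15 °C, then warmed to 5 °C; the feed brings no volume worth counting

- the best flask by amount of target, in percent of the starting material charged; "all alike" if 1.5 percentage points covers them all (epsilon / delta / gamma / beta / zeta / eta / all alike)
- amount of target at the end, in percent of the starting material charged, epsilon
- amount of target at the end, in percent of the starting material charged, delta
- amount of target at the end, in percent of the starting material charged, gamma
- amount of target at the end, in percent of the starting material charged, beta
- amount of target at the end, in percent of the starting material charged, zeta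
- amount of target at the end, in percent of the starting material charged, eta

- percent here means starting material units held: one side product B counts as two
- a doubled species enters its step squared and goes two at a time
- at 5 °C the constants are as listed, elsewhere as the activation energies and enthalpies make them

    starting material + reagent ⇌ target (K1 = 1.51 L mol⁻¹, k1 = 3.16 L mol⁻¹ h⁻¹, Ea1 = 64.0 kJ mol⁻¹, ΔH1 = 24.0 kJ mol⁻¹)
    reagent + target → over-reaction product (k2 = 0.184 L mol⁻¹ h⁻¹, Ea2 = 61.0 kJ mol⁻¹)
    starting material + 2 reagent → side product A (k3 = 4.09 L² mol⁻² h⁻¹, Ea3 = 38.0 kJ mol⁻¹)
    starting material + target → side product B (k4 = 0.517 L mol⁻¹ h⁻¹, Ea4 = 52.0 kJ mol⁻¹)
    (constants at 5 °C)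

I wrote S for starting material, R for reagent, T for target, K for the equilibrium constant of the first step and k for its forward rate constant. In delta, target falls back with a half-life of 0.331 h, far shorter than its half-lives of 6.7 h towards side product B and 14 h towards over-reaction product, with the other concentrations as charged. So I set the forward rate over the back rate of the first step equal to one, and time dropped out:

k[S][R] ÷ ((k/K)[T]) = one, so [T] = K[R] × [S]

As charged at 5 °C, G = K[R] = 0.393. I called G the holding ratio, the target standing per unit of free starting material at pre-equilibrium. I then turned the settings one after the other.

- **Time:** S has a half-life of 2.5 h towards side product A as charged in delta, and that step spends R two at a time. I expected [S] and G to fall together, taking target down with them.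
- **Feeding S, steadily or in portions:** this slows that loss while S is held low, so I expected more of S and R to survive than in delta.
- **Feeding R:** the loss goes with [R] squared, so I expected a gain here too.
- **Cold:** the first step is endothermic by 24.0 kJ mol⁻¹, so K shrinks in the cold. In gamma and eta the last 1.00 h at 5 °C outlasts the fall-back half-life at that temperature, so I expected cold to save S and R and the warm stretch to bring target back towards [T] = K[R] × [S] with the listed K.

I ranked delta last and eta first, but I reckoned no end amounts by hand.

The forecast named eta, with 11 % for epsilon, 7.7 % for delta, 12.3 % for gamma, 11.2 % for beta, 12.5 % for zeta and 14.4 % for eta. Its ground was: “The target stays close to a weak, fast equilibrium”.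

The simulation gave 7.57 % for delta, the lowest, and delta left to 60.0 h held 0.978 %. Feeding S gave 10.8 % in epsilon and 10.8 % in beta, and feeding R gave 12.4 % in zeta. The cold start gave 12.2 % in gamma, and cold feeding gave 14.3 % in eta, the highest.

In delta at 1.46 h, target fell back 22 times faster than it went on. In eta at the end, at 5 °C, reagent stood at 56.8 % of its charge, so G came to 0.223, and with starting material at 63.1 % of its charge that estimated target at 14.1 % of the starting material charged, against the computed 14.3 %.

A neighbouring flask, like delta but with 0.050 M of starting material, read reagent 75.1 % and starting material 29.1 % of their charges at 6.00 h, so G came to 0.295 and the estimate of target to 8.60 % of the starting material charged. The computed target there was 9.06 %.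

Its constants are invented; no experiment stands behind them.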